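**Strategy.** Everything rests on cutting two bonds at neighbouring cyclobutane carbons of the target: the bond between the cyclopentane CH2 and its cyclobutane CH, and the bond between the adjacent cyclobutane CH and the octyl chain, which stand trans across a former cyclobutene C=C. One radical chain forms both: a primary radical on an iodomethyl arm closes the cyclopentane 5-exo onto a cis-fused bicyclo[4.2.0]octa-3,7-diene, and the cyclobutyl radical takes allyl from tin on the convex face. The substrate arises from an endo Diels–Alder reaction of cyclobutenone with a butenolide-derived (Z)-2-silyloxydiene; its enol silyl ether masks the ketone until a Saegusa oxidation, and a Cr/Ni closure forms the last ring.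

Key step: step 15

Remark: locants for 14–19 are those of bicyclo[4.2.0]octane (C1/C6 ring fusion, C7/C8 four-ring carbons, C2 bears the side chain, C3 the silyloxy group). The six-ring ketone travels from step 10 to step 17 as its TBS enol ether and the two side-chain oxygens as separate silyl ethers; the carbon skeleton and the bond-forming events of the key step are unaffected. TBS = tert-butyldimethylsilyl, TIPS = triisopropylsilyl.

Step 1
Reactants: 1 (S)-5-(hydroxymethyl)furan-2(5H)-one
Product: 2 (S)-5-[(tert-butyldimethylsilyloxy)methyl]furan-2(5H)-one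
Conditions: TBSCl, imidazole, CH2Cl2, 0 °C to rt
Reagents that add atoms: tert-butyldimethylsilyl chloride, CC(C)(C)[Si](C)(C)Cl
Why: Imidazole-promoted O-silylation of a primary alcohol (silyl ether formation); the C5 stereocentre is not involved.

Step 2
Reactants: 2 silylated butenolide; 3 methanol
Product: 4 (4R,5S)-5-[(tert-butyldimethylsilyloxy)methyl]-4-(hydroxymethyl)dihydrofuran-2(3H)-one (4,5-trans)
Conditions: hν (350 nm, Pyrex), benzophenone (0.2 equiv), degassed MeOH as solvent, rt
Reagents that add atoms: none
Why: Benzophenone-sensitised photochemical radical conjugate addition: the hydroxymethyl radical formed by hydrogen abstraction from methanol adds to C4 of the butenolide on the face opposite the C5 silyloxymethyl group, which sets the new C4 centre trans to C5.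

Step 3
Reactants: 4 hydroxymethyl lactone
Product: 5 (4R,5S)-5-[(tert-butyldimethylsilyloxy)methyl]-4-[(pivaloyloxy)methyl]dihydrofuran-2(3H)-one
Conditions: PivCl, pyridine, DMAP (cat.), CH2Cl2, 0 °C
Reagents that add atoms: pivaloyl chloride, CC(C)(C)C(=O)Cl
Why: Acylation of the primary alcohol (esterification); the pivalate should survive Grignard and amide bases and can later be removed reductively beside an enol silyl ether.

Step 4
Reactants: 5 pivaloyloxymethyl lactone
Product: 6 (3R,4S)-5-(tert-butyldimethylsilyloxy)-4-hydroxy-N-methoxy-N-methyl-3-[(pivaloyloxy)methyl]pentanamide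
Conditions: MeNH(OMe)·HCl, AlMe3, CH2Cl2, 0 °C to rt; Rochelle salt work-up
Reagents that add atoms: N,O-dimethylhydroxylamine hydrochloride, CNOC.Cl
Why: Weinreb aminolysis of a γ-lactone by the aluminium amide; the strained lactone should react well before the hindered pivalate, and no stereocentre is touched.

Step 5
Reactants: 6 hydroxy Weinreb amide
Product: 7 (3R,4S)-5-(tert-butyldimethylsilyloxy)-N-methoxy-N-methyl-3-[(pivaloyloxy)methyl]-4-(triisopropylsilyloxy)pentanamide
Conditions: TIPSOTf, 2,6-lutidine, CH2Cl2, −78 to 0 °C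
Reagents that add atoms: triisopropylsilyl trifluoromethanesulfonate, CC(C)[Si](C(C)C)(C(C)C)OS(=O)(=O)C(F)(F)F
Why: Silyl triflate silylation of the secondary alcohol; it blocks relactonisation and installs the bulky group that later shields one diene face.

Step 6
Reactants: 7 Weinreb amide; 8 vinylmagnesium bromide
Product: 9 (5R,6S)-7-(tert-butyldimethylsilyloxy)-5-[(pivaloyloxy)methyl]-6-(triisopropylsilyloxy)hept-1-en-3-one
Conditions: THF, −20 to 0 °C; cold aqueous quench
Reagents that add atoms: none
Why: Weinreb ketone synthesis: the Grignard reagent adds once to give a chelated tetrahedral intermediate that releases the vinyl ketone only on quench, so over-addition and attack on the pivalate should be avoided.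

Step 7
Reactants: 9 vinyl ketone
Product: 10 (3Z,5R,6S)-3,7-bis(tert-butyldimethylsilyloxy)-5-[(pivaloyloxy)methyl]-6-(triisopropylsilyloxy)hepta-1,3-diene
Conditions: TBSOTf, Et3N, CH2Cl2, −78 to 0 °C
Reagents that add atoms: tert-butyldimethylsilyl trifluoromethanesulfonate, CC(C)(C)[Si](C)(C)OS(=O)(=O)C(F)(F)F
Why: Soft enolisation with O-silylation at the only enolisable CH2 gives the cross-conjugated 2-silyloxydiene; the Z enol ether is expected because the branched C5 substituent prefers to lie cis to oxygen, away from the vinyl group.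

Step 8
Reactants: 11 3-oxocyclobutane-1-carboxylic acid
Product: 12 3-bromocyclobutan-1-one
Conditions: HgO, Br2, MgSO4, CH2Cl2, reflux
Reagents that add atoms: bromine, BrBr
Why: Bromodecarboxylation of the carboxylic acid (Cristol–Firth variant of the Hunsdiecker reaction); no stereocentre is present.

Step 9
Reactants: 12 3-bromocyclobutanone
Product: 13 cyclobut-2-en-1-one
Conditions: n-Bu3N, rt; distilled under reduced pressure into a −78 °C trap and used as a cold solution
Reagents that add atoms: none
Why: Amine-induced dehydrobromination (E1cB) of a β-bromoketone; the volatile strained enone is removed from the base as it forms.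

Step 10
Reactants: 10 (Z)-2-silyloxydiene; 13 cyclobutenone
Product: 14 (1S,2S,6R)-3-(tert-butyldimethylsilyloxy)-2-[(2R,3S)-4-(tert-butyldimethylsilyloxy)-1-(pivaloyloxy)-3-(triisopropylsilyloxy)butan-2-yl]bicyclo[4.2.0]oct-3-en-7-one (H-1/H-2/H-6 all cis)
Conditions: 13 (1.5 equiv), toluene, BHT (trace), 0 °C to rt
Reagents that add atoms: none
Why: Thermal Diels–Alder reaction of a strained dienophile: the endo transition state together with the outward-pointing substituent of the Z diene puts the side chain cis to the four-membered ring, and the diene face is chosen by the allylic centre, whose C–H eclipses the enol ether (A1,3 strain) so that the dienophile adds on the CH2OPiv side, away from the CH(OTIPS)CH2OTBS branch; the regiochemistry set by the silyloxy group is immaterial after step 12.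

Step 11
Reactants: 14 cyclobutanone
Product: 15 N-tosylhydrazone of 14 at C7 ((1R,2S,6R); C=N geometry not defined)
Conditions: TsNHNH2, THF, 4 Å MS, rt
Reagents that add atoms: p-toluenesulfonyl hydrazide, Cc1ccc(cc1)S(=O)(=O)NN
Why: Hydrazone condensation; the strained cyclobutanone should condense without acid catalysis, which keeps the enol silyl ether intact.

Step 12
Reactants: 15 tosylhydrazone
Product: 16 (1R,2S,6S)-3-(tert-butyldimethylsilyloxy)-2-[(2R,3S)-4-(tert-butyldimethylsilyloxy)-1-(pivaloyloxy)-3-(triisopropylsilyloxy)butan-2-yl]bicyclo[4.2.0]octa-3,7-diene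
Conditions: LDA (4 equiv), THF, −78 °C to rt
Reagents that add atoms: none
Why: Shapiro reaction: the dianion forms at the less hindered C8 methylene, loses sulfinate and N2, and the cyclobutenyl anion is protonated by diisopropylamine to give the C7=C8 alkene; the ring-fusion centres are not touched.

Step 13
Reactants: 16 pivalate
Product: 17 (1R,2S,6S)-3-(tert-butyldimethylsilyloxy)-2-[(2R,3S)-4-(tert-butyldimethylsilyloxy)-1-hydroxy-3-(triisopropylsilyloxy)butan-2-yl]bicyclo[4.2.0]octa-3,7-diene
Conditions: DIBAL-H (2.5 equiv), CH2Cl2, −78 °C; Rochelle salt work-up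
Reagents that add atoms: none
Why: Reductive ester cleavage by an aluminium hydride; silyl ethers, the enol silyl ether and the cyclobutene are inert to DIBAL-H at low temperature, and no fluoride, acid or free alkoxide is generated.

Step 14
Reactants: 17 primary alcohol
Product: 19 (1R,2S,6S)-3-(tert-butyldimethylsilyloxy)-2-[(2S,3S)-4-(tert-butyldimethylsilyloxy)-1-iodo-3-(triisopropylsilyloxy)butan-2-yl]bicyclo[4.2.0]octa-3,7-diene (cyclisation substrate), via primary mesylate 18 (not isolated)
Conditions: MsCl, Et3N, CH2Cl2, 0 °C; then NaI, acetone, 55 °C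
Reagents that add atoms: methanesulfonyl chloride, CS(=O)(=O)Cl (in 18); sodium iodide, [Na+].[I-] (in 19)
Why: Sulfonylation followed by Finkelstein SN2 displacement at a primary carbon; the neutral conditions avoid free iodine and acid, both of which would attack the enol silyl ether.

Step 15
Reactants: 19 iodide; 20 allyltributylstannane
Product: 21 allyl tricycle: the former CH2I carbon bonded to C8 of 19 (new cis-fused cyclopentane) and allyl on C7 trans to that bond; TBS enol ether and TBS/TIPS ethers unchanged
Conditions: 20 (4 equiv), AIBN (0.2 equiv, in portions), degassed benzene, 80 °C, 0.05 M in 19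
Reagents that add atoms: none
Why: Tin-mediated radical chain: Bu3Sn• abstracts iodine from 19, the primary radical adds to C8 of the cyclobutene, and the cyclobutyl radical at C7 adds to allyltributylstannane, whose β-scission returns Bu3Sn•. The closest known reaction type is a 5-exo radical cyclisation terminated by Keck allylation of the cyclised radical. The cyclopentane closes in 5-exo-trig mode onto the strained C7=C8 bond; because the arm and the four-membered ring are cis on the six-membered ring, the new bond can only form on the concave face, which fixes C8 as a cis ring fusion. The C7 centre is set by the trap: the bulky stannane should reach the cyclobutyl radical from the convex face, anti to the new cyclopentane bond and to the six-membered ring, so allyl and the cyclopentane CH2 end up trans. The step needs ring closure to outrun direct allylation of the primary radical and 6-endo attack at C7; strain release and the proximity of C8 should make cyclisation much faster than the slow bimolecular allyl transfer at this stannane concentration, and the electron-rich enol silyl ether, reachable only in 4-exo or 5-endo mode, should stay untouched.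

Step 16
Reactants: 21 allyl tricycle; 22 1-bromopentane
Product: 24 n-octyl tricycle (allyl group of 21 extended to n-octyl), via B-alkyl-9-BBN adduct 23 (not isolated)
Conditions: 9-BBN, THF, 0 °C to rt; then 22, Pd(OAc)2 (4 mol%), PCy3 (8 mol%), K3PO4·H2O, THF, rt
Reagents that add atoms: 9-borabicyclo[3.3.1]nonane, B1C2CCCC1CCC2 (boron fragment in 23 only)
Why: Anti-Markovnikov hydroboration of the terminal alkene (far faster than that of the trisubstituted enol silyl ether, which meanwhile shields the ketone from the borane) followed by Pd/PCy3-catalysed alkyl–alkyl Suzuki–Miyaura coupling with a primary bromide; no stereocentre is affected.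

Step 17
Reactants: 24 enol silyl ether
Product: 25 tricyclic enone: C3 ketone conjugated with a new C4=C5 double bond (former bicyclooctene locants); octyl and TBS/TIPS ethers unchanged
Conditions: Pd(OAc)2 (1.1 equiv), MeCN, rt to 40 °C
Reagents that add atoms: none
Why: Saegusa–Ito oxidation: Pd(II) converts the enol silyl ether into a palladium enolate and syn β-hydride elimination gives the enone, with the regiochemistry fixed by the position of the enol ether.

Step 18
Reactants: 25 bis-silyl ether
Product: 26 primary alcohol (CH2OTBS of 25 converted to CH2OH; secondary TIPS ether retained)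
Conditions: HF·pyridine, pyridine, THF, 0 °C
Reagents that add atoms: none
Why: Selective desilylation: buffered HF cleaves the unhindered primary TBS ether much faster than the secondary TIPS ether.

Step 19
Reactants: 26 primary alcohol
Product: 27 α-(triisopropylsilyloxy) aldehyde (CH2OH of 26 oxidised to CHO)
Conditions: Dess–Martin periodinane, CH2Cl2, 0 °C to rt; used at once
Reagents that add atoms: none
Why: Dess–Martin oxidation under non-basic conditions, which should leave the α-silyloxy stereocentre and the enone untouched.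

Step 20
Reactants: 27 aldehyde; 28 methyl (triphenylphosphoranylidene)acetate
Product: 30 methyl (Z)-2-iodo-4-(triisopropylsilyloxy)but-2-enoate carried at C4 by the tricyclic enone (iodine cis to the carbinol carbon), via iodo ylide 29 (not isolated)
Conditions: 28, NIS, CH2Cl2, −20 °C; then 27, rt
Reagents that add atoms: N-iodosuccinimide, O=C1CCC(=O)N1I
Why: Wittig olefination with a stabilised α-iodo ylide made by iodination of the ester ylide; the stabilised ylide should place the ester trans to the aldehyde residue (the Z iodoenoate) and ignore the enone ketone.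

Step 21
Reactants: 30 (Z)-iodoenoate
Product: 31 tetracyclic methyl ester: TIPS ether of the methyl ester of the target (new cyclohexene ring; tertiary OH cis to the adjacent ring-fusion H)
Conditions: CrCl2 (6 equiv), NiCl2 (2 mol%), degassed DMSO, rt, 5 mM
Reagents that add atoms: none
Why: Intramolecular Nozaki–Hiyama–Kishi reaction: Ni inserts into the C–I bond, transmetalation gives an alkenylchromium(III) that adds 1,2 to the ketone and closes the six-membered ring; the three-atom tether, anchored on a pseudo-axial bond next to the carbonyl, can only reach the carbonyl face on its own side, which sets the tertiary carbinol cis-fused.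

Step 22
Reactants: 31 tetracyclic silyl ether ester
Product: 33 target acid CNP0106718.3, via diol methyl ester 32 (not isolated)
Conditions: TBAF, THF, 0 °C to rt; then LiOH, H2O/MeOH, rt; 0.5 M HCl to pH 4 at 0 °C
Reagents that add atoms: lithium hydroxide, [Li+].[OH-]
Why: Fluoride desilylation followed in the same flask by saponification of the methyl ester; fluoride and base avoid the acid that could ionise the doubly allylic tertiary alcohol, and no stereocentre is affected.

**Compound list**

1 | (S)-5-(hydroxymethyl)furan-2(5H)-one | O=C1C=C[C@@H](CO)O1 | starting material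
2 | (S)-5-[(tert-butyldimethylsilyloxy)methyl]furan-2(5H)-one | O=C1C=C[C@@H](CO[Si](C)(C)C(C)(C)C)O1 | intermediate
3 | methanol | CO | starting material
4 | (4R,5S)-5-[(tert-butyldimethylsilyloxy)methyl]-4-(hydroxymethyl)dihydrofuran-2(3H)-one | O=C1C[C@H](CO)[C@@H](CO[Si](C)(C)C(C)(C)C)O1 | intermediate
5 | (4R,5S)-5-[(tert-butyldimethylsilyloxy)methyl]-4-[(pivaloyloxy)methyl]dihydrofuran-2(3H)-one | O=C1C[C@H](COC(=O)C(C)(C)C)[C@@H](CO[Si](C)(C)C(C)(C)C)O1 | intermediate
6 | (3R,4S)-5-(tert-butyldimethylsilyloxy)-4-hydroxy-N-methoxy-N-methyl-3-[(pivaloyloxy)methyl]pentanamide | CON(C)C(=O)C[C@H](COC(=O)C(C)(C)C)[C@H](O)CO[Si](C)(C)C(C)(C)C | intermediate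
7 | (3R,4S)-5-(tert-butyldimethylsilyloxy)-N-methoxy-N-methyl-3-[(pivaloyloxy)methyl]-4-(triisopropylsilyloxy)pentanamide | CON(C)C(=O)C[C@H](COC(=O)C(C)(C)C)[C@H](O[Si](C(C)C)(C(C)C)C(C)C)CO[Si](C)(C)C(C)(C)C | intermediate
8 | vinylmagnesium bromide | C=C[Mg]Br | starting material
9 | (5R,6S)-7-(tert-butyldimethylsilyloxy)-5-[(pivaloyloxy)methyl]-6-(triisopropylsilyloxy)hept-1-en-3-one | C=CC(=O)C[C@H](COC(=O)C(C)(C)C)[C@H](O[Si](C(C)C)(C(C)C)C(C)C)CO[Si](C)(C)C(C)(C)C | intermediate
10 | (3Z,5R,6S)-3,7-bis(tert-butyldimethylsilyloxy)-5-[(pivaloyloxy)methyl]-6-(triisopropylsilyloxy)hepta-1,3-diene | C=C/C(O[Si](C)(C)C(C)(C)C)=C/[C@H](COC(=O)C(C)(C)C)[C@H](O[Si](C(C)C)(C(C)C)C(C)C)CO[Si](C)(C)C(C)(C)C | intermediate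
11 | 3-oxocyclobutane-1-carboxylic acid | O=C1CC(C1)C(=O)O | starting material
12 | 3-bromocyclobutan-1-one | O=C1CC(Br)C1 | intermediate
13 | cyclobut-2-en-1-one | O=C1CC=C1 | intermediate
14 | (1S,2S,6R)-3-(tert-butyldimethylsilyloxy)-2-[(2R,3S)-4-(tert-butyldimethylsilyloxy)-1-(pivaloyloxy)-3-(triisopropylsilyloxy)butan-2-yl]bicyclo[4.2.0]oct-3-en-7-one | CC(C)(C)C(=O)OC[C@H]([C@H](O[Si](C(C)C)(C(C)C)C(C)C)CO[Si](C)(C)C(C)(C)C)[C@@H]1[C@@H]2CC(=O)[C@@H]2CC=C1O[Si](C)(C)C(C)(C)C | intermediate
15 | N-tosylhydrazone of 14 at C7, (1R,2S,6R) | CC(C)(C)C(=O)OC[C@H]([C@H](O[Si](C(C)C)(C(C)C)C(C)C)CO[Si](C)(C)C(C)(C)C)[C@@H]1[C@@H]2CC(=NNS(=O)(=O)c3ccc(C)cc3)[C@@H]2CC=C1O[Si](C)(C)C(C)(C)C | intermediate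
16 | (1R,2S,6S)-3-(tert-butyldimethylsilyloxy)-2-[(2R,3S)-4-(tert-butyldimethylsilyloxy)-1-(pivaloyloxy)-3-(triisopropylsilyloxy)butan-2-yl]bicyclo[4.2.0]octa-3,7-diene | CC(C)(C)C(=O)OC[C@H]([C@H](O[Si](C(C)C)(C(C)C)C(C)C)CO[Si](C)(C)C(C)(C)C)[C@@H]1[C@@H]2C=C[C@@H]2CC=C1O[Si](C)(C)C(C)(C)C | intermediate
17 | (1R,2S,6S)-3-(tert-butyldimethylsilyloxy)-2-[(2R,3S)-4-(tert-butyldimethylsilyloxy)-1-hydroxy-3-(triisopropylsilyloxy)butan-2-yl]bicyclo[4.2.0]octa-3,7-diene | OC[C@H]([C@H](O[Si](C(C)C)(C(C)C)C(C)C)CO[Si](C)(C)C(C)(C)C)[C@@H]1[C@@H]2C=C[C@@H]2CC=C1O[Si](C)(C)C(C)(C)C | intermediate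
18 | methanesulfonate of 17 | CS(=O)(=O)OC[C@H]([C@H](O[Si](C(C)C)(C(C)C)C(C)C)CO[Si](C)(C)C(C)(C)C)[C@@H]1[C@@H]2C=C[C@@H]2CC=C1O[Si](C)(C)C(C)(C)C | intermediate (not isolated)
19 | (1R,2S,6S)-3-(tert-butyldimethylsilyloxy)-2-[(2S,3S)-4-(tert-butyldimethylsilyloxy)-1-iodo-3-(triisopropylsilyloxy)butan-2-yl]bicyclo[4.2.0]octa-3,7-diene | IC[C@H]([C@H](O[Si](C(C)C)(C(C)C)C(C)C)CO[Si](C)(C)C(C)(C)C)[C@@H]1[C@@H]2C=C[C@@H]2CC=C1O[Si](C)(C)C(C)(C)C | intermediate
20 | allyltributylstannane | C=CC[Sn](CCCC)(CCCC)CCCC | starting material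
21 | allyl tricycle (6-5-4 core, TBS enol ether in the six-membered ring, allyl on the cyclobutane trans to the cyclopentane CH2, (1S)-2-(TBSO)-1-(TIPSO)ethyl side chain on the cyclopentane) | C=CC[C@H]1[C@@H]2CC=C(O[Si](C)(C)C(C)(C)C)[C@@H]3[C@@H]([C@H](O[Si](C(C)C)(C(C)C)C(C)C)CO[Si](C)(C)C(C)(C)C)C[C@H]1[C@H]23 | intermediate
22 | 1-bromopentane | CCCCCBr | starting material
23 | B-alkyl-9-BBN adduct of 21 (boron on the terminal carbon) | C1CCC2CCCC1B2CCC[C@H]3[C@@H]4CC=C(O[Si](C)(C)C(C)(C)C)[C@@H]5[C@@H]([C@H](O[Si](C(C)C)(C(C)C)C(C)C)CO[Si](C)(C)C(C)(C)C)C[C@H]3[C@H]45 | intermediate (not isolated)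
24 | n-octyl tricycle (octyl in place of the allyl group of 21) | CCCCCCCC[C@H]1[C@@H]2CC=C(O[Si](C)(C)C(C)(C)C)[C@@H]3[C@@H]([C@H](O[Si](C(C)C)(C(C)C)C(C)C)CO[Si](C)(C)C(C)(C)C)C[C@H]1[C@H]23 | intermediate
25 | tricyclic cyclohexenone with octyl, OTIPS and CH2OTBS groups | CCCCCCCC[C@H]1[C@@H]2C=CC(=O)[C@@H]3[C@@H]([C@H](O[Si](C(C)C)(C(C)C)C(C)C)CO[Si](C)(C)C(C)(C)C)C[C@H]1[C@H]23 | intermediate
26 | primary alcohol from 25 (CH2OH, TIPS ether retained) | CCCCCCCC[C@H]1[C@@H]2C=CC(=O)[C@@H]3[C@@H]([C@H](O[Si](C(C)C)(C(C)C)C(C)C)CO)C[C@H]1[C@H]23 | intermediate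
27 | α-(triisopropylsilyloxy) aldehyde from 26 | CCCCCCCC[C@H]1[C@@H]2C=CC(=O)[C@@H]3[C@@H]([C@H](O[Si](C(C)C)(C(C)C)C(C)C)C=O)C[C@H]1[C@H]23 | intermediate
28 | methyl (triphenylphosphoranylidene)acetate | COC(=O)C=P(c1ccccc1)(c1ccccc1)c1ccccc1 | starting material
29 | methyl iodo(triphenylphosphoranylidene)acetate | COC(=O)C(I)=P(c1ccccc1)(c1ccccc1)c1ccccc1 | intermediate (not isolated)
30 | methyl (Z)-2-iodo-4-(triisopropylsilyloxy)but-2-enoate attached at C4 to the tricyclic enone | CCCCCCCC[C@H]1[C@@H]2C=CC(=O)[C@@H]3[C@@H]([C@H](O[Si](C(C)C)(C(C)C)C(C)C)/C=C(\I)C(=O)OC)C[C@H]1[C@H]23 | intermediate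
31 | tetracyclic methyl ester, secondary alcohol as TIPS ether | CCCCCCCC[C@H]1[C@@H]2C=C[C@]3(O)C(C(=O)OC)=C[C@@H](O[Si](C(C)C)(C(C)C)C(C)C)[C@H]4C[C@H]1[C@H]2[C@@H]43 | intermediate
32 | methyl ester of the target (diol) | CCCCCCCC[C@H]1[C@@H]2C=C[C@]3(O)C(C(=O)OC)=C[C@@H](O)[C@H]4C[C@H]1[C@H]2[C@@H]43 | intermediate (not isolated)
33 | CNP0106718.3, tetracyclic dihydroxy acid | CCCCCCCC[C@H]1[C@@H]2C=C[C@]3(O)C(C(=O)O)=C[C@@H](O)[C@H]4C[C@H]1[C@H]2[C@@H]43 | target

**Step count.** Total: 22 steps. Longest linear sequence: 20 steps (from 1 through steps 1–7 and 10–22); steps 8–9 supply cyclobutenone.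

**Steps most likely to fail**

1. Step 15 (radical cyclisation with allyl capture). Allyl transfer may reach the primary radical before it cyclises, or the chain may stall because the hindered cyclobutyl radical adds too slowly to the stannane, so that reduction and oligomers take over. Fallback: setting out from iodide 19, a nickel-catalysed radical cyclisation/alkyl–alkyl Negishi cascade (NiCl2(py)4, the enantiomer of s-Bu-Pybox matched to 19, n-octylzinc bromide, THF, rt) would form the same ring bond and deliver the whole octyl chain by nickel capture of the cyclobutyl radical on the convex face. It makes no compound outside the list (F0) and comes back to the route at 24.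

2. Step 21 (Cr/Ni ring closure onto the ketone). The electron-poor alkenylchromium may add too slowly to a ketone, so that loss of iodine by protonation or reduction of the enone competes. Fallback: setting out from iodoenoate 30, iodine–magnesium exchange (i-PrMgCl·LiCl, THF, −78 °C) would give the alkenylmagnesium chloride F1, which should close onto the ketone as an intramolecular Grignard addition under the same geometric constraint and, after quench, come back to the route at 31.

3. Step 12 (Shapiro reaction on the cyclobutanone hydrazone). The hydrazone anion may decompose by a carbene pathway with ring contraction, or deprotonation may occur at the wrong α-carbon, before the strained alkenyl anion forms. Fallback: setting out from ketone 14 (leaving out 15), kinetic enolisation at the C8 methylene and O-triflation (KHMDS, PhNTf2, THF, −78 °C) would give the cyclobutenyl triflate F2. Palladium-catalysed formate reduction of this enol triflate (Pd(OAc)2, PPh3, HCO2H, n-Bu3N, DMF, 60 °C) would come back to the route at 16.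

**Further compounds**

F0 | step 15 | none | none
F1 | step 21 | alkenylmagnesium chloride from 30 (MgCl in place of I) | CCCCCCCC[C@H]1[C@@H]2C=CC(=O)[C@@H]3[C@@H]([C@H](O[Si](C(C)C)(C(C)C)C(C)C)/C=C(\[Mg]Cl)C(=O)OC)C[C@H]1[C@H]23
F2 | step 12 | cyclobutenyl triflate from 14 (C7 enol triflate, C7=C8) | CC(C)(C)C(=O)OC[C@H]([C@H](O[Si](C(C)C)(C(C)C)C(C)C)CO[Si](C)(C)C(C)(C)C)[C@@H]1[C@@H]2C=C(OS(=O)(=O)C(F)(F)F)[C@@H]2CC=C1O[Si](C)(C)C(C)(C)C
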